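**Plan**

Ring A is the seven-membered carbocycle C1, C5–C10 (chain C2–C4/C15 on C1, C14 methyl on C10); ring B is the γ-lactone on C6–O/C7–C11 (C11–C13); β is the face of ring A that carries the C9 oxygen, α the opposite face.
Retrosynthetic cuts, in order: C5 angelate ester, C11=C13 methylene, lactone C6–O bond (carboxylate displacement), C7–C11 bond (conjugate addition to a C6–C7 enone), then C1–C2 and C10–C14 together.
Enabling feature: in ring A, C9 (O), C10 (CH3), C1 (O and the four-carbon chain) and C5 (O) are contiguous and map onto the γ-, β-, α- and carbonyl carbons of a 2-alkoxy-4-silyloxycyclohept-2-enone.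
Forward: cyclohepta-1,3-diene → (R)-4-silyloxy enone → its 2-(4-methoxybenzyloxy) derivative; one-flask methyl cuprate addition/aldol with (E)-but-2-enal attaches C14 and C2–C15; ring B is then annulated (Michael addition at C7, bromination–lactonisation at C6); C5, C11 and C2 are adjusted last.
Stereochemistry: C9 from an enantioselective Kornblum–DeLaMare desymmetrisation; C10 anti to C9–O; C1 by aldehyde attack anti to C10–CH3 (the ether oxygen is already on C1 and so stays α); C7 anti to C9–O; C6 by SN2 inversion of a 6β-bromide; C5 by hydride delivery from the C1 hydroxyl.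

Key step: step 7

Remark on the chemistry: the C2 carbinol formed in step 7 is not controlled; compounds 12–30 are carried as a pair of C2 epimers (centre left undefined in the SMILES) that converge in step 18.
Abbreviations: PMB = 4-methoxybenzyl, TBS = tert-butyldimethylsilyl, TES = triethylsilyl, TMS = trimethylsilyl.

**Route**

Step 1
Reactants: 1 cyclohepta-1,3-diene
Product: 2 6,7-dioxabicyclo[3.2.2]non-8-ene (meso endoperoxide)
Conditions: O2, tetraphenylporphyrin (cat.), visible light, CH2Cl2, 0 °C
Reagents that add atoms: dioxygen, O=O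
Why: Singlet oxygen adds suprafacially across the s-cis diene in a [4+2] cycloaddition, so the peroxide bridge is necessarily cis and the product is meso.

Step 2
Reactants: 2 6,7-dioxabicyclo[3.2.2]non-8-ene
Product: 3 (R)-4-hydroxycyclohept-2-en-1-one
Conditions: 9-O-acetyl-6′-hydroxy cinchona alkaloid base (10 mol %), CH2Cl2, rt
Reagents that add atoms: none
Why: In this enantioselective Kornblum–DeLaMare rearrangement the chiral amine removes one of the two enantiotopic bridgehead hydrogens (at C5), O–O cleavage gives the C5 ketone and leaves the C9 carbinol, and the R configuration is secured by choosing the appropriate quinine- or quinidine-derived pseudoenantiomer of the catalyst.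

Step 3
Reactants: 3 (R)-4-hydroxycyclohept-2-en-1-one
Product: 4 (R)-4-(tert-butyldimethylsilyloxy)cyclohept-2-en-1-one
Conditions: TBSCl, imidazole, DMF, 0 °C to rt
Reagents that add atoms: tert-butyldimethylsilyl chloride, CC(C)(C)[Si](C)(C)Cl
Why: Imidazole-mediated silylation of the secondary alcohol is mild enough to avoid isomerisation of the γ-hydroxy enone to the 1,4-diketone.

Step 4
Reactants: 4 (R)-4-(tert-butyldimethylsilyloxy)cyclohept-2-en-1-one
Product: 5 (4R)-4-(tert-butyldimethylsilyloxy)-2,3-epoxycycloheptan-1-one (oxirane α; anti to the silyl ether)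
Conditions: 30 % H2O2, benzyltrimethylammonium hydroxide (cat.), THF, 0 °C
Reagents that add atoms: hydrogen peroxide, OO
Why: Weitz–Scheffer nucleophilic epoxidation, in which hydroperoxide adds to C10 anti to the C9 silyl ether and the enolate closes the oxirane (both new centres become sp2 again in step 6).

Step 5
Reactants: 5 (4R)-4-(tert-butyldimethylsilyloxy)-2,3-epoxycycloheptan-1-one
Product: 6 3-hydroxy-2-(4-methoxybenzyloxy)-4-(tert-butyldimethylsilyloxy)cycloheptan-1-one (C1–OPMB β; C10–OH α; C9–OTBS β)
Conditions: 4-methoxybenzyl alcohol (3 equiv), NaH (0.2 equiv), THF, 0 °C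
Reagents that add atoms: 4-methoxybenzyl alcohol, COc1ccc(CO)cc1
Why: Alkoxide opening of an α,β-epoxy ketone occurs by SN2 attack at the carbonyl-activated α-carbon C1 with inversion, the established entry to 2-alkoxy-3-hydroxy ketones, and catalytic base at 0 °C limits retro-aldol opening.

Step 6
Reactants: 6 3-hydroxy-2-(4-methoxybenzyloxy)-4-(tert-butyldimethylsilyloxy)cycloheptan-1-one
Product: 8 (R)-2-(4-methoxybenzyloxy)-4-(tert-butyldimethylsilyloxy)cyclohept-2-en-1-one, via C10 mesylate 7 (not isolated)
Conditions: MsCl, Et3N, CH2Cl2, 0 °C to rt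
Reagents that add atoms: none
Why: Mesylation of the C10 hydroxyl is followed by E1cB elimination through the C5 enolate, which restores the C1=C10 double bond as a diosphenol ether without touching C9.

Step 7
Reactants: 8 (R)-2-(4-methoxybenzyloxy)-4-(tert-butyldimethylsilyloxy)cyclohept-2-en-1-one and 9 (E)-but-2-enal
Product: 12 2-[(E)-1-hydroxybut-2-enyl]-2-(4-methoxybenzyloxy)-3-methyl-4-(tert-butyldimethylsilyloxy)cycloheptan-1-one (C9–OTBS β; C10–CH3 α; C1–OPMB α; C1 chain β; C2 epimers), via lithium enolate 10 (not isolated), via chlorozinc enolate 11 (not isolated)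
Conditions: Me2CuLi (from MeLi and CuI), Et2O/THF, −78 to −40 °C; ZnCl2, THF, −78 °C; then 9, −78 °C; aq. NH4Cl
Reagents that add atoms: lithium dimethylcuprate, [Li+].C[Cu-]C
Why: Me2CuLi (monovalent copper) forms a π-complex with the enone, adds oxidatively at C10 to a trivalent copper β-adduct and eliminates reductively to give the C10–C14 bond and the tetrasubstituted lithium enolate 10, which after exchange with ZnCl2 (divalent zinc) adds as the less basic chlorozinc enolate 11 to the carbonyl of (E)-but-2-enal through a closed six-membered Zimmerman–Traxler transition state to form C1–C2. The closest known reaction type is the three-component cuprate conjugate addition–aldol coupling of 4-silyloxycycloalk-2-enones used for prostaglandin assembly, together with cuprate additions to 2-alkoxy enones. No ring is closed in this step. C10 is controlled by the C9 silyl ether (methyl enters the α-face, anti to it) and C1 by the new C10 methyl (the aldehyde enters the β-face, anti to it), which gives the trans,trans array and leaves the C1 ether oxygen on the α-face, cis to the methyl; the oxygen is therefore placed on C1 before the carbon electrophile arrives, because hydroxylation of a C1–H ketone would deliver oxygen anti to the methyl, on the wrong face. The step needs facial selectivity at two centres and 1,2-selectivity toward the enal: the single stereocentre at C9 relays the former, while regiospecific enolate formation at C1 and the hard zinc enolate at −78 °C secure the latter, and the C2 configuration is irrelevant because C2 is oxidised later.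

Step 8
Reactants: 12 aldol adduct
Product: 13 C2 triethylsilyl ether of 12
Conditions: TESOTf, 2,6-lutidine, CH2Cl2, −78 °C
Reagents that add atoms: triethylsilyl trifluoromethanesulfonate, CC[Si](CC)(CC)OS(=O)(=O)C(F)(F)F
Why: Silyl triflate/2,6-lutidine silylation of the hindered allylic carbinol is fast at low temperature and not basic enough to trigger retro-aldol cleavage of the β-hydroxy ketone.

Step 9
Reactants: 13 C2 triethylsilyl ether
Product: 15 cyclohept-2-en-1-one with the C6=C7 double bond (other groups as in 13), via trimethylsilyl enol ether 14 (not isolated)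
Conditions: LiN(i-Pr)2, TMSCl, THF, −78 °C; then Pd(OAc)2, MeCN, rt
Reagents that add atoms: none
Why: Saegusa–Ito dehydrogenation, in which the ketone can enolise only toward C6 because C1 is quaternary and Pd(OAc)2 converts the silyl enol ether into the enone by β-hydride elimination.

Step 10
Reactants: 16 trimethylsilyl acetate
Product: 17 1,1-bis(trimethylsilyloxy)ethene
Conditions: LiN(i-Pr)2, THF, −78 °C; TMSCl, −78 °C to rt
Reagents that add atoms: chlorotrimethylsilane, C[Si](C)(C)Cl
Why: O-Silylation of the lithium enolate of the silyl ester gives the ketene bis(silyl) acetal, a known acetic acid enolate equivalent.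

Step 11
Reactants: 15 C6=C7 enone and 17 1,1-bis(trimethylsilyloxy)ethene
Product: 19 keto acid bearing CH2CO2H on the α-face of C7 (C5 ketone; other groups as in 13), via bis(trimethylsilyl) adduct 18 (not isolated)
Conditions: TMSOTf (10 mol %), CH2Cl2, −78 °C; aq. citric acid work-up
Reagents that add atoms: none
Why: Mukaiyama–Michael addition, in which the silyl ketene acetal attacks C7 of the activated enone on the α-face, anti to the pseudoaxial C9 silyl ether (1,3-trans, as for 5-substituted cycloalkenones), and work-up hydrolyses both trimethylsilyl groups.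

Step 12
Reactants: 19 keto acid
Product: 21 keto lactone (cis-fused γ-lactone; C6–O and C7–C11 both α; C5 ketone; C1–OPMB), via 6β-bromo keto acid 20 (not isolated)
Conditions: LiN(SiMe3)2 (2.2 equiv), THF, −78 °C; NBS, −78 °C; then DMF, 0 °C to rt
Reagents that add atoms: none
Why: The C6 enolate of the dianion is brominated anti to the C7 side chain and the carboxylate then displaces bromide intramolecularly by SN2 with inversion (5-exo-tet), which can only give the cis-fused lactone with the C6–O bond on the α-face.

Step 13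
Reactants: 21 keto lactone
Product: 22 keto lactone with free tertiary C1 hydroxyl
Conditions: DDQ, CH2Cl2/pH 7 buffer, 0 °C to rt
Reagents that add atoms: none
Why: Oxidative cleavage of the electron-rich 4-methoxybenzyl ether through its benzylic oxocarbenium ion leaves the silyl ethers, lactone and ketone untouched.

Step 14
Reactants: 22 hydroxy keto lactone
Product: 23 C1,C5-diol lactone (5β-OH; trans to the C1 hydroxyl)
Conditions: Me4NBH(OAc)3, MeCN/AcOH (1:1), −20 °C
Reagents that add atoms: none
Why: Hydroxyl-directed reduction, in which the C1 hydroxyl exchanges onto boron and delivers hydride intramolecularly to the α-face of the C5 ketone, giving the anti (trans) diol typical of acyloxyborohydride reductions of hydroxy ketones.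

Step 15
Reactants: 23 diol lactone
Product: 26 α-methylene lactone diol, via Mannich base 24 (not isolated), via methiodide 25 (not isolated)
Conditions: LiN(SiMe3)2 (3.3 equiv), THF, −78 °C; Me2N=CH2 I (Eschenmoser's salt); then MeI, MeOH, rt; NaHCO3, CH2Cl2/H2O
Reagents that add atoms: N,N-dimethylmethyleneiminium iodide, C=[N+](C)C.[I-]
Why: Mannich reaction of the lactone enolate (the two hydroxyls masked in situ as lithium alkoxides), N-methylation and base-induced elimination is the standard α-methylenation of γ-lactones, and at this stage the lactone holds the only enolisable C–H.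

Step 16
Reactants: 26 α-methylene lactone diol and 27 angelic acid
Product: 29 C5 angelate, via mixed anhydride 28 (not isolated)
Conditions: 2,4,6-trichlorobenzoyl chloride, Et3N, toluene, rt; then 26, 80 °C
Reagents that add atoms: none
Why: Yamaguchi-type esterification through the mixed anhydride acylates the secondary C5 hydroxyl in preference to the tertiary C1 hydroxyl, and the absence of a nucleophilic catalyst preserves the Z (angelate) geometry.

Step 17
Reactants: 29 C5 angelate
Product: 30 C2 allylic alcohol (C9–OTBS retained)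
Conditions: AcOH/THF/H2O (3:1:1), rt
Reagents that add atoms: none
Why: Acid hydrolysis cleaves the allylic triethylsilyl ether much faster than the secondary tert-butyldimethylsilyl ether.

Step 18
Reactants: 30 C2 allylic alcohol
Product: 31 C2 (E)-enone with C9 silyl ether
Conditions: Dess–Martin periodinane, NaHCO3, CH2Cl2, 0 °C to rt
Reagents that add atoms: none
Why: Dess–Martin oxidation of the secondary allylic alcohol gives the crotonoyl ketone; both C2 epimers converge and the tertiary C1 hydroxyl cannot be oxidised.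

Step 19
Reactants: 31 C9 silyl ether
Product: 32 CNP0149130.1
Conditions: HF·pyridine, pyridine, THF, 0 °C to rt
Reagents that add atoms: none
Why: Fluoride-mediated cleavage of the remaining silyl ether under buffered, weakly acidic conditions is compatible with the angelate, the enone and the α-methylene lactone.

**Compound list**

1 | cyclohepta-1,3-diene | C1=CC=CCCC1 | starting material
2 | 6,7-dioxabicyclo[3.2.2]non-8-ene | C1CC[C@@H]2C=C[C@H]1OO2 | intermediate
3 | (R)-4-hydroxycyclohept-2-en-1-one | C1CC[C@@H](O)C=CC1=O | intermediate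
4 | (R)-4-(tert-butyldimethylsilyloxy)cyclohept-2-en-1-one | C1CC[C@@H](O[Si](C)(C)C(C)(C)C)C=CC1=O | intermediate
5 | (4R)-4-(tert-butyldimethylsilyloxy)-2,3-epoxycycloheptan-1-one, α-oxirane | C1CC[C@@H](O[Si](C)(C)C(C)(C)C)[C@@H]2O[C@@H]2C1=O | intermediate
6 | 3-hydroxy-2-(4-methoxybenzyloxy)-4-(tert-butyldimethylsilyloxy)cycloheptan-1-one | C1CC[C@@H](O[Si](C)(C)C(C)(C)C)[C@H](O)[C@@H](OCc2ccc(OC)cc2)C1=O | intermediate
7 | C10 mesylate of 6 | C1CC[C@@H](O[Si](C)(C)C(C)(C)C)[C@H](OS(C)(=O)=O)[C@@H](OCc2ccc(OC)cc2)C1=O | intermediate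
8 | (R)-2-(4-methoxybenzyloxy)-4-(tert-butyldimethylsilyloxy)cyclohept-2-en-1-one | C1CC[C@@H](O[Si](C)(C)C(C)(C)C)C=C(OCc2ccc(OC)cc2)C1=O | intermediate
9 | (E)-but-2-enal | C/C=C/C=O | starting material
10 | lithium enolate after methyl transfer | C1CC[C@@H](O[Si](C)(C)C(C)(C)C)[C@H](C)C(OCc2ccc(OC)cc2)=C1O[Li] | intermediate
11 | chlorozinc enolate | C1CC[C@@H](O[Si](C)(C)C(C)(C)C)[C@H](C)C(OCc2ccc(OC)cc2)=C1O[Zn]Cl | intermediate
12 | aldol adduct (C2 epimers) | C1CC[C@@H](O[Si](C)(C)C(C)(C)C)[C@H](C)[C@@](OCc2ccc(OC)cc2)(C(O)/C=C/C)C1=O | intermediate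
13 | C2 triethylsilyl ether | C1CC[C@@H](O[Si](C)(C)C(C)(C)C)[C@H](C)[C@@](OCc2ccc(OC)cc2)(C(O[Si](CC)(CC)CC)/C=C/C)C1=O | intermediate
14 | C5 trimethylsilyl enol ether (C5=C6) | C1C[C@@H](O[Si](C)(C)C(C)(C)C)[C@H](C)[C@@](OCc2ccc(OC)cc2)(C(O[Si](CC)(CC)CC)/C=C/C)C(O[Si](C)(C)C)=C1 | intermediate
15 | C6=C7 enone | C1=CC[C@@H](O[Si](C)(C)C(C)(C)C)[C@H](C)[C@@](OCc2ccc(OC)cc2)(C(O[Si](CC)(CC)CC)/C=C/C)C1=O | intermediate
16 | trimethylsilyl acetate | CC(=O)O[Si](C)(C)C | starting material
17 | 1,1-bis(trimethylsilyloxy)ethene | C=C(O[Si](C)(C)C)O[Si](C)(C)C | intermediate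
18 | bis(trimethylsilyl) Michael adduct | [C@@H]1(CC(=O)O[Si](C)(C)C)C[C@@H](O[Si](C)(C)C(C)(C)C)[C@H](C)[C@@](OCc2ccc(OC)cc2)(C(O[Si](CC)(CC)CC)/C=C/C)C(O[Si](C)(C)C)=C1 | intermediate
19 | keto acid (C7 side chain α) | C1[C@H](CC(=O)O)C[C@@H](O[Si](C)(C)C(C)(C)C)[C@H](C)[C@@](OCc2ccc(OC)cc2)(C(O[Si](CC)(CC)CC)/C=C/C)C1=O | intermediate
20 | 6β-bromo keto acid | Br[C@H]1[C@H](CC(=O)O)C[C@@H](O[Si](C)(C)C(C)(C)C)[C@H](C)[C@@](OCc2ccc(OC)cc2)(C(O[Si](CC)(CC)CC)/C=C/C)C1=O | intermediate
21 | keto lactone, C1–OPMB | C1C(=O)O[C@@H]2[C@H]1C[C@@H](O[Si](C)(C)C(C)(C)C)[C@H](C)[C@@](OCc3ccc(OC)cc3)(C(O[Si](CC)(CC)CC)/C=C/C)C2=O | intermediate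
22 | keto lactone, C1–OH | C1C(=O)O[C@@H]2[C@H]1C[C@@H](O[Si](C)(C)C(C)(C)C)[C@H](C)[C@@](O)(C(O[Si](CC)(CC)CC)/C=C/C)C2=O | intermediate
23 | C1,C5-diol lactone | C1C(=O)O[C@@H]2[C@H]1C[C@@H](O[Si](C)(C)C(C)(C)C)[C@H](C)[C@@](O)(C(O[Si](CC)(CC)CC)/C=C/C)[C@H]2O | intermediate
24 | C11 dimethylaminomethyl lactone (Mannich base) | CN(C)CC1C(=O)O[C@@H]2[C@H]1C[C@@H](O[Si](C)(C)C(C)(C)C)[C@H](C)[C@@](O)(C(O[Si](CC)(CC)CC)/C=C/C)[C@H]2O | intermediate
25 | methiodide of 24 | C[N+](C)(C)CC1C(=O)O[C@@H]2[C@H]1C[C@@H](O[Si](C)(C)C(C)(C)C)[C@H](C)[C@@](O)(C(O[Si](CC)(CC)CC)/C=C/C)[C@H]2O.[I-] | intermediate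
26 | α-methylene lactone diol | C=C1C(=O)O[C@@H]2[C@H]1C[C@@H](O[Si](C)(C)C(C)(C)C)[C@H](C)[C@@](O)(C(O[Si](CC)(CC)CC)/C=C/C)[C@H]2O | intermediate
27 | angelic acid, (Z)-2-methylbut-2-enoic acid | C/C=C(/C)C(=O)O | starting material
28 | angelic 2,4,6-trichlorobenzoic anhydride | C/C=C(/C)C(=O)OC(=O)c1c(Cl)cc(Cl)cc1Cl | intermediate
29 | C5 angelate (C2–OTES, C9–OTBS) | C=C1C(=O)O[C@@H]2[C@H]1C[C@@H](O[Si](C)(C)C(C)(C)C)[C@H](C)[C@@](O)(C(O[Si](CC)(CC)CC)/C=C/C)[C@H]2OC(=O)/C(C)=C\C | intermediate
30 | C2 allylic alcohol (C9–OTBS) | C=C1C(=O)O[C@@H]2[C@H]1C[C@@H](O[Si](C)(C)C(C)(C)C)[C@H](C)[C@@](O)(C(O)/C=C/C)[C@H]2OC(=O)/C(C)=C\C | intermediate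
31 | C2 enone (C9–OTBS) | C=C1C(=O)O[C@@H]2[C@H]1C[C@@H](O[Si](C)(C)C(C)(C)C)[C@H](C)[C@@](O)(C(=O)/C=C/C)[C@H]2OC(=O)/C(C)=C\C | intermediate
32 | CNP0149130.1 | C=C1C(=O)O[C@@H]2[C@H]1C[C@@H](O)[C@H](C)[C@@](O)(C(=O)/C=C/C)[C@H]2OC(=O)/C(C)=C\C | target

**Step count and risks**

Total steps: 19. Longest linear sequence: 18 (steps 1–9 and 11–19; step 10 prepares a reagent).

Step 7. Methyl transfer to the donor-substituted enone may be slow, and the aldol at the crowded C1 may revert before quenching. The fallback separates the two bond formations, sets out from 8 and returns at 12. Me2CuLi with TMSCl (THF, −78 °C) should give the trimethylsilyl enol ether F1 by chlorosilane-accelerated conjugate addition, methyl again anti to the C9 ether. F1 is isolated and joined to 9 in a BF3·OEt2-mediated Mukaiyama aldol reaction (CH2Cl2, −78 °C, open transition state, attack anti to the C10 methyl).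

Step 11. The silyl ketene acetal may attack the β-face of C7, or discriminate poorly between the faces of the flexible seven-membered enone. The resulting C7 epimer cannot be corrected later. The fallback relays the C7 configuration from C5 instead of the remote C9 ether, sets out from 15 and returns at 23. 1,2-Reduction (NaBH4, CeCl3·7H2O, MeOH, −78 °C; hydride expected anti to the pseudoaxial C1 ether oxygen) should give the 5α allylic alcohol F2. Acetylation (Ac2O, pyridine, DMAP) gives the allylic acetate F3. Ireland–Claisen rearrangement (LiN(i-Pr)2, TMSCl, THF, −78 °C to reflux) transfers the acetate carbon suprafacially to the α-face of C7 and moves the double bond to C5–C6, giving the C7 acetic acid F4. Epoxidation (mCPBA, NaHCO3, CH2Cl2) on the β-face, away from the C7 side chain and the C1 ether, is followed by camphorsulfonic acid-catalysed 5-exo opening of the oxirane at C6 by the α-disposed acid. Only this epoxide diastereomer can lactonise, and it gives the hydroxy lactone F5 with the C5 hydroxyl β and the lactone cis-fused. DDQ removal of the 4-methoxybenzyl ether then gives 23.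

Step 5. The alkoxide may attack the carbonyl or C10, the C10 alkoxide may undergo retro-aldol ring opening, or base may erode the C9 stereocentre. The fallback avoids alkoxide, sets out from 4 and returns at 8. Dihydroxylation (OsO4 cat., N-methylmorpholine N-oxide, acetone/H2O) anti to the silyl ether should give the cis-diol F6. 1,1′-Carbonyldiimidazole converts it into the cyclic carbonate F7. With Et3N this undergoes E1cB opening and decarboxylation to the 2-hydroxy enone (diosphenol) F8. Mitsunobu etherification (4-methoxybenzyl alcohol, PPh3, diisopropyl azodicarboxylate, THF, 0 °C) gives 8.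

**Further compounds**

F1 | step 7 | trimethylsilyl enol ether of the methyl adduct | C1CC[C@@H](O[Si](C)(C)C(C)(C)C)[C@H](C)C(OCc2ccc(OC)cc2)=C1O[Si](C)(C)C
F2 | step 11 | 5α allylic alcohol (C6=C7) | C1=CC[C@@H](O[Si](C)(C)C(C)(C)C)[C@H](C)[C@@](OCc2ccc(OC)cc2)(C(O[Si](CC)(CC)CC)/C=C/C)[C@@H]1O
F3 | step 11 | allylic acetate of F2 | C1=CC[C@@H](O[Si](C)(C)C(C)(C)C)[C@H](C)[C@@](OCc2ccc(OC)cc2)(C(O[Si](CC)(CC)CC)/C=C/C)[C@@H]1OC(C)=O
F4 | step 11 | C7 acetic acid with C5=C6 double bond | [C@@H]1(CC(=O)O)C[C@@H](O[Si](C)(C)C(C)(C)C)[C@H](C)[C@@](OCc2ccc(OC)cc2)(C(O[Si](CC)(CC)CC)/C=C/C)C=C1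
F5 | step 11 | hydroxy lactone, C1–OPMB, 5β-OH | C1C(=O)O[C@@H]2[C@H]1C[C@@H](O[Si](C)(C)C(C)(C)C)[C@H](C)[C@@](OCc3ccc(OC)cc3)(C(O[Si](CC)(CC)CC)/C=C/C)[C@H]2O
F6 | step 5 | 2,3-cis-diol (both hydroxyls α) | C1CC[C@@H](O[Si](C)(C)C(C)(C)C)[C@H](O)[C@H](O)C1=O
F7 | step 5 | cyclic carbonate of F6 | C1CC[C@@H](O[Si](C)(C)C(C)(C)C)[C@@H]2OC(=O)O[C@@H]2C1=O
F8 | step 5 | (R)-2-hydroxy-4-(tert-butyldimethylsilyloxy)cyclohept-2-en-1-one | C1CC[C@@H](O[Si](C)(C)C(C)(C)C)C=C(O)C1=O
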